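Target 18 is robinetinidol-(4β→8)-gallocatechin (upper unit: rings A, C, B; gallocatechin unit: rings D, F, E); it is reached by hydrogenolysis of nine benzyl ethers, and the upper 3-OH is made from a C3–Si bond by oxidation with retention.
Feature that carries the strategy: ring C holds C2, C3, C4 as 2,3-trans-3,4-cis; its O1–C2 and C3–C4 bonds are the pair formed when the ortho-quinone methide O1=C8a–C4a=C4 of ring A adds to a C2=C3 alkene, and O3 is cis to the C4–C8 bond, so it lies beside O7 of ring D and a silicon standing in for O3 can be bound to O7.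
Key disconnection: intramolecular [4+2] of that ortho-quinone methide with an (E)-styrylsilane held as the O7 silyl ether; the quinone methide comes from an ortho-hydroxybenzhydrol, cut at C4–C4a into 3-benzyloxyphenol (ring A) and an 8-formyl gallocatechin (ring D).
Fragments: benzylated 8-formyl-7-hydroxygallocatechin from (+)-gallocatechin (rings D, F, E bought intact, C2/C3 of the lower unit bought); the alkenyl(chloro)silane (ring B, C2, C3) from 3,4,5-tris(benzyloxy)benzaldehyde via the alkyne and hydrosilylation.
Ring order: rings D, F, E, A and B are present from the start; ring C and a temporary six-membered oxasilacycle close together in the key step; the oxasilacycle is opened again by the oxidation.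

Key step: step 10

Assumption: the sense of facial induction by the chiral phosphoric acid on this substrate cannot be predicted with confidence; both hands of the acid are to be run in parallel in step 10, and the enantiomer that gives the (2R,3S,4R) adduct is the one adopted.

Step 1
Reactants: 1 (+)-gallocatechin
Product: 2 5,7,3',4',5'-penta-O-benzyl-(+)-gallocatechin (2R,3S; free 3-OH)
Conditions: BnBr (5.5 equiv), K2CO3, DMF, 0 °C → rt, argon
Reagents that add atoms: benzyl bromide, BrCc1ccccc1
Why: Williamson etherification in which K2CO3 deprotonates only the five phenols, so the secondary 3-OH stays free and C2 and C3 are not touched.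

Step 2
Reactants: 2 5,7,3',4',5'-penta-O-benzyl-(+)-gallocatechin
Product: 3 hexa-O-benzyl-(+)-gallocatechin (2R,3S)
Conditions: NaH, BnBr, n-Bu4NI (cat.), DMF, 0 °C → rt
Reagents that add atoms: benzyl bromide, BrCc1ccccc1
Why: Williamson etherification of the sodium alkoxide of the 3-OH, which masks the only remaining hydroxyl so that step 8 can silylate a single oxygen; no stereocentre is involved.

Step 3
Reactants: 3 hexa-O-benzyl-(+)-gallocatechin
Product: 4 8-bromo-hexa-O-benzylgallocatechin (2R,3S)
Conditions: NBS (1.05 equiv), CH2Cl2, −78 °C → 0 °C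
Reagents that add atoms: N-bromosuccinimide, O=C1CCC(=O)N1Br
Why: electrophilic aromatic bromination of the phloroglucinol-type ring D, which in 3-O-protected 5,7-di-O-benzylflavans is known to go to C8 and not to C6, while the tribenzyloxyphenyl ring E is less activated.

Step 4
Reactants: 4 8-bromo-hexa-O-benzylgallocatechin
Product: 6 8-formyl-hexa-O-benzylgallocatechin (2R,3S), via 8-lithio-hexa-O-benzylgallocatechin 5 (not isolated)
Conditions: n-BuLi, THF, −78 °C; DMF, −78 °C → 0 °C; sat. aq NH4Cl
Reagents that add atoms: N,N-dimethylformamide, CN(C)C=O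
Why: bromine–lithium exchange at −78 °C outruns benzylic deprotonation of the benzyl ethers, and the aryllithium is formylated by DMF (Bouveault aldehyde synthesis), the tetrahedral adduct collapsing on work-up.

Step 5
Reactants: 6 8-formyl-hexa-O-benzylgallocatechin
Product: 7 8-formyl-7-hydroxy-3,5,3',4',5'-penta-O-benzylgallocatechin (2R,3S)
Conditions: MgBr2·OEt2 (1.5 equiv), toluene–Et2O, rt → 60 °C; 1 M HCl
Reagents that add atoms: none
Why: chelation-controlled ether cleavage in which magnesium bound between the formyl oxygen and O7 activates only the benzyl ether ortho to the aldehyde and bromide removes the benzyl group by SN2, whereas the 5-O-benzyl group is para to the aldehyde and the O1–C2 bond sits at a secondary ring carbon.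

Step 6
Reactants: 8 3,4,5-tris(benzyloxy)benzaldehyde
Product: 9 1,2,3-tris(benzyloxy)-5-ethynylbenzene
Conditions: dimethyl (1-diazo-2-oxopropyl)phosphonate, K2CO3, MeOH–THF, 0 °C → rt
Reagents that add atoms: dimethyl (1-diazo-2-oxopropyl)phosphonate, COP(=O)(OC)C(=[N+]=[N-])C(C)=O
Why: Ohira–Bestmann homologation, in which the diazomethylphosphonate anion set free by methanolysis adds to the aldehyde and olefination, loss of N2 and 1,2-hydrogen shift give the terminal alkyne; the aldehyde has no alpha hydrogen and benzyl ethers are inert.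

Step 7
Reactants: 9 1,2,3-tris(benzyloxy)-5-ethynylbenzene
Product: 10 chloro(diisopropyl)[(E)-2-[3,4,5-tris(benzyloxy)phenyl]ethenyl]silane (used crude)
Conditions: HSi(i-Pr)2Cl, Pt2[(CH2=CHSiMe2)2O]3 (cat., zerovalent platinum), P(t-Bu)3 (cat.), THF, rt → 50 °C; volatiles removed under argon
Reagents that add atoms: chlorodiisopropylsilane, CC(C)[SiH](Cl)C(C)C
Why: platinum-catalysed alkyne hydrosilylation (Chalk–Harrod mechanism) adds Si–H syn, and the bulky phosphine directs silicon to the terminal carbon, which should give the (E)-styrylsilane with the Si–Cl bond intact under anhydrous conditions.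

Step 8
Reactants: 7 8-formyl-7-hydroxy-3,5,3',4',5'-penta-O-benzylgallocatechin; 10 chloro(diisopropyl)[(E)-2-[3,4,5-tris(benzyloxy)phenyl]ethenyl]silane
Product: 11 7-O-{diisopropyl[(E)-2-[3,4,5-tris(benzyloxy)phenyl]ethenyl]silyl}-8-formyl-3,5,3',4',5'-penta-O-benzylgallocatechin (2R,3S)
Conditions: imidazole, DMAP (cat.), CH2Cl2, 0 °C → rt
Reagents that add atoms: none
Why: O-silylation of the only free hydroxyl (the acidic 7-OH) by the chlorosilane, with imidazole as base and nucleophilic catalyst; aldehyde, alkene and benzyl ethers are untouched.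

Step 9
Reactants: 11 silyl ether aldehyde; 12 3-(benzyloxy)phenol
Product: 14 ortho-hydroxybenzhydrol (4-benzyloxy-2-hydroxyphenyl carbinol at C8 of ring D; both carbinol epimers; used crude), via bromomagnesium 3-benzyloxyphenoxide 13 (not isolated)
Conditions: 12, EtMgBr (0.95 equiv per 12), Et2O, 0 °C; solvent changed to CH2Cl2; 11, 0 °C → rt; pH 7 phosphate buffer, 0 °C
Reagents that add atoms: none
Why: ortho-specific hydroxyalkylation of a bromomagnesium phenoxide, in which magnesium in a non-coordinating solvent holds phenoxide and aldehyde in a six-membered transition state so that only an ortho carbon bonds, the one para to the benzyloxy group being the less hindered; no free EtMgBr remains to attack the aldehyde, and the uncontrolled carbinol centre becomes planar in step 10.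

Step 10
Reactants: 14 ortho-hydroxybenzhydrol (both epimers)
Product: 16 silicon-bridged cycloadduct (upper ring C closed; cis-fused oxasilacycle through C3–Si and O7–Si; upper unit 2R,3S,4R), via ring A ortho-quinone methide 15 (not isolated)
Conditions: 3,3'-bis(2,4,6-triisopropylphenyl)-1,1'-binaphthyl-2,2'-diyl hydrogen phosphate (10 mol %, the enantiomer that gives the (2R,3S,4R) adduct), 5 Å MS, toluene, −20 °C → rt
Reagents that add atoms: none
Why: Proposed new method: the phosphoric acid ionises either carbinol epimer of 14 with loss of water to the (E)-ortho-quinone methide 15 of ring A, the only ring with a free ortho hydroxyl because O7 of ring D is silylated, and the tethered (E)-vinylsilane then adds across O1=C8a–C4a=C4 in an asynchronous inverse-electron-demand hetero-Diels–Alder reaction in which the silicon-bearing carbon (future C3) bonds to C4, positive charge builds at C2 (benzylic to ring B and beta to silicon) and O1 then closes on C2. The closest known reaction types are phosphoric acid catalysed [4+2] additions of ortho-quinone methides, generated from ortho-hydroxybenzhydrols, to styrenes, the intramolecular hetero-Diels–Alder step in domino Knoevenagel reactions of O-prenylsalicylaldehydes, which has the same aryl–O–X–alkene tether and gives cis-fused products, and silicon-tethered Diels–Alder reactions followed by oxidation of the C–Si bond. Ring C closes as the six-membered ring of the hetero-Diels–Alder reaction (C3–C4 and O1–C2 bonds), and the oxasilacycle C3–C4–C8–C7–O–Si closes at the same time as the six-membered ring of an intramolecular cycloaddition whose four-atom tether links the diene terminus C4 to the proximal alkene carbon (read stepwise, a 6-exo attack of the alkene on the methide carbon followed by capture of the benzylic cation by O1). C2 and C3 come out trans because the E alkene adds suprafacially, C3 and C4 come out cis because the short aryl–O–Si tether can only reach C4 folded under the heterodiene (cis ring fusion, silicon endo, ring B exo), and the absolute configuration (2R,3S,4R) is fixed by the pi-face of the ortho-quinone methide that its hydrogen-bonded chiral phosphate leaves open. The step needs this one face and needs the beta-silyl cation to close on O1 before it loses silicon: the remote C2 aryl of ring F next to C8 is expected to give only a weak facial bias, so the catalyst is relied on, while the two isopropyl groups and the exclusion of water and other nucleophiles by the 5 Å sieves guard the silicon.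

Step 11
Reactants: 16 silicon-bridged cycloadduct
Product: 17 nona-O-benzyl robinetinidol-(4β→8)-gallocatechin with free upper 3-OH and free 7-OH on ring D
Conditions: 30% aq H2O2, KHCO3, THF–MeOH (1:1), rt → 40 °C; aq Na2S2O3
Reagents that add atoms: hydrogen peroxide, OO
Why: Tamao oxidation, in which hydroperoxide adds to the aryloxy-activated silicon and C3 migrates from silicon to oxygen with retention, so the silicon cis to ring D becomes the 3,4-cis hydroxyl while the aryl O–Si bond is hydrolysed to the 7-OH; fluoride is left out because a fluorosilicate could expel O1 by beta-elimination.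

Step 12
Reactants: 17 nona-O-benzyl dimer
Product: 18 robinetinidol-(4β→8)-gallocatechin (target)
Conditions: H2 (1 atm), Pd(OH)2/C, THF–MeOH (1:1), rt; filtration under argon, freeze-drying
Reagents that add atoms: none
Why: catalytic hydrogenolysis of the nine benzyl ethers, under which the cyclic benzylic C2–O1 bonds and the doubly benzylic C4–H of benzylated proanthocyanidins are known to persist; no stereocentre is affected.

Compound list
1 | (+)-gallocatechin, (2R,3S)-2-(3,4,5-trihydroxyphenyl)chromane-3,5,7-triol | Oc1cc(O)c2c(c1)O[C@H](c1cc(O)c(O)c(O)c1)[C@@H](O)C2 | starting material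
2 | 5,7,3',4',5'-penta-O-benzyl-(+)-gallocatechin, (2R,3S)-5,7-bis(benzyloxy)-2-[3,4,5-tris(benzyloxy)phenyl]chroman-3-ol | c1c(OCc3ccccc3)cc(OCc3ccccc3)c2c1O[C@H](c1cc(OCc3ccccc3)c(OCc3ccccc3)c(OCc3ccccc3)c1)[C@@H](O)C2 | intermediate
3 | hexa-O-benzyl-(+)-gallocatechin, (2R,3S)-3,5,7-tris(benzyloxy)-2-[3,4,5-tris(benzyloxy)phenyl]chromane | c1c(OCc3ccccc3)cc(OCc3ccccc3)c2c1O[C@H](c1cc(OCc3ccccc3)c(OCc3ccccc3)c(OCc3ccccc3)c1)[C@@H](OCc1ccccc1)C2 | intermediate
4 | 8-bromo-hexa-O-benzylgallocatechin (2R,3S) | Brc1c(OCc3ccccc3)cc(OCc3ccccc3)c2c1O[C@H](c1cc(OCc3ccccc3)c(OCc3ccccc3)c(OCc3ccccc3)c1)[C@@H](OCc1ccccc1)C2 | intermediate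
5 | 8-lithio-hexa-O-benzylgallocatechin (2R,3S; not isolated) | [Li]c1c(OCc3ccccc3)cc(OCc3ccccc3)c2c1O[C@H](c1cc(OCc3ccccc3)c(OCc3ccccc3)c(OCc3ccccc3)c1)[C@@H](OCc1ccccc1)C2 | intermediate
6 | 8-formyl-hexa-O-benzylgallocatechin, (2R,3S)-3,5,7-tris(benzyloxy)-2-[3,4,5-tris(benzyloxy)phenyl]chromane-8-carbaldehyde | O=Cc1c(OCc3ccccc3)cc(OCc3ccccc3)c2c1O[C@H](c1cc(OCc3ccccc3)c(OCc3ccccc3)c(OCc3ccccc3)c1)[C@@H](OCc1ccccc1)C2 | intermediate
7 | 8-formyl-7-hydroxy-3,5,3',4',5'-penta-O-benzylgallocatechin (2R,3S) | O=Cc1c(O)cc(OCc3ccccc3)c2c1O[C@H](c1cc(OCc3ccccc3)c(OCc3ccccc3)c(OCc3ccccc3)c1)[C@@H](OCc1ccccc1)C2 | intermediate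
8 | 3,4,5-tris(benzyloxy)benzaldehyde | O=Cc1cc(OCc2ccccc2)c(OCc2ccccc2)c(OCc2ccccc2)c1 | starting material
9 | 1,2,3-tris(benzyloxy)-5-ethynylbenzene | C#Cc1cc(OCc2ccccc2)c(OCc2ccccc2)c(OCc2ccccc2)c1 | intermediate
10 | chloro(diisopropyl)[(E)-2-[3,4,5-tris(benzyloxy)phenyl]ethenyl]silane | CC(C)[Si](Cl)(C(C)C)/C=C/c1cc(OCc2ccccc2)c(OCc2ccccc2)c(OCc2ccccc2)c1 | intermediate
11 | 7-O-{diisopropyl[(E)-2-[3,4,5-tris(benzyloxy)phenyl]ethenyl]silyl}-8-formyl-3,5,3',4',5'-penta-O-benzylgallocatechin (2R,3S) | O=Cc1c(O[Si](C(C)C)(C(C)C)/C=C/c3cc(OCc4ccccc4)c(OCc4ccccc4)c(OCc4ccccc4)c3)cc(OCc3ccccc3)c2c1O[C@H](c1cc(OCc3ccccc3)c(OCc3ccccc3)c(OCc3ccccc3)c1)[C@@H](OCc1ccccc1)C2 | intermediate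
12 | 3-(benzyloxy)phenol | Oc1cccc(OCc2ccccc2)c1 | starting material
13 | bromomagnesium 3-(benzyloxy)phenoxide (not isolated) | Br[Mg]Oc1cccc(OCc2ccccc2)c1 | intermediate
14 | ortho-hydroxybenzhydrol: [4-(benzyloxy)-2-hydroxyphenyl] carbinol on C8 of the silylated ring D, both carbinol epimers, gallocatechin unit (2R,3S) | OC(c1ccc(OCc2ccccc2)cc1O)c1c(O[Si](C(C)C)(C(C)C)/C=C/c3cc(OCc4ccccc4)c(OCc4ccccc4)c(OCc4ccccc4)c3)cc(OCc3ccccc3)c2c1O[C@H](c1cc(OCc3ccccc3)c(OCc3ccccc3)c(OCc3ccccc3)c1)[C@@H](OCc1ccccc1)C2 | intermediate
15 | (E)-ortho-quinone methide of ring A: 3-(benzyloxy)-6-(arylmethylidene)cyclohexa-2,4-dien-1-one, aryl = C8 of the silylated ring D (not isolated) | O=C1C=C(OCc2ccccc2)C=C/C1=C\c1c(O[Si](C(C)C)(C(C)C)/C=C/c2cc(OCc3ccccc3)c(OCc3ccccc3)c(OCc3ccccc3)c2)cc(OCc2ccccc2)c2c1O[C@H](c1cc(OCc3ccccc3)c(OCc3ccccc3)c(OCc3ccccc3)c1)[C@@H](OCc1ccccc1)C2 | intermediate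
16 | cycloadduct: upper unit (2R,3S,4R), 2,3-trans-3,4-cis, C3–Si(i-Pr)2–O7 bridge forming a cis-fused six-membered oxasilacycle; lower unit (2R,3S) | C(c1ccccc1)Oc1ccc2c(c1)O[C@H](c1cc(OCc5ccccc5)c(OCc5ccccc5)c(OCc5ccccc5)c1)[C@@H]3[C@H]2c2c(O[Si]3(C(C)C)C(C)C)cc(OCc3ccccc3)c4c2O[C@H](c2cc(OCc3ccccc3)c(OCc3ccccc3)c(OCc3ccccc3)c2)[C@@H](OCc2ccccc2)C4 | intermediate
17 | nona-O-benzyl robinetinidol-(4β→8)-gallocatechin, free 3-OH (upper unit, 2R,3S,4R) and free 7-OH (ring D) | C(c1ccccc1)Oc1ccc2c(c1)O[C@H](c1cc(OCc5ccccc5)c(OCc5ccccc5)c(OCc5ccccc5)c1)[C@@H](O)[C@H]2c2c(O)cc(OCc3ccccc3)c4c2O[C@H](c2cc(OCc3ccccc3)c(OCc3ccccc3)c(OCc3ccccc3)c2)[C@@H](OCc2ccccc2)C4 | intermediate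
18 | robinetinidol-(4β→8)-gallocatechin, upper unit (2R,3S,4R), lower unit (2R,3S) | Oc1ccc2c(c1)O[C@H](c1cc(O)c(O)c(O)c1)[C@@H](O)[C@H]2c1c(O)cc(O)c2c1O[C@H](c1cc(O)c(O)c(O)c1)[C@@H](O)C2 | target

Total step count: 12
Longest linear sequence: 10 steps (1 → 2 → 3 → 4 → 6 → 7 → 11 → 14 → 16 → 17 → 18; steps 1–5 and 8–12)

Steps most likely to fail

Step 10 (the proposed cycloaddition). The beta-silyl cation may lose silicon before O1 closes, which would give an open-chain alkene. The alkene may add to the wrong pi-face of the ortho-quinone methide. The quinone methide may also be trapped between molecules. The fallback uses the known acid-mediated coupling of a flavan-4-yl cation with a phloroglucinol-type flavan-3-ol. It sets out from 1: (+)-dihydrorobinetin F1 (bought) is reduced with NaBH4 in ethanol to the 2,3-trans-3,4-trans flavan-3,4-diol (+)-leucorobinetinidin F2. F2 is ionised at C4 in 0.1 M aqueous HCl at room temperature in the presence of an excess of 1. Ring D should capture the cation mainly at C8 and from both faces. The 3,4-cis (4β→8) dimer, expected beside a 3,4-trans epimer that is likely to predominate and beside 6-linked isomers, is separated on Sephadex LH-20. The fallback comes back to the route at 18.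

Step 9 (hydroxyalkylation). The weakly nucleophilic phenoxide may add only slowly to the hindered, electron-rich aldehyde. The magnesium centre may ionise the doubly activated carbinol before it is isolated. It may also promote transfer of the silyl group from O7 to the new alkoxide. The fallback is an aryllithium addition at low temperature and sets out from 11. 4-Bromoresorcinol F3 (bought) is monobenzylated (BnBr, K2CO3, acetone) at the less hindered hydroxyl para to bromine to give 5-(benzyloxy)-2-bromophenol F4, the isomer being removed by chromatography. n-BuLi (2.1 equiv, Et2O–THF, −78 → 0 °C) converts F4 into lithium 5-(benzyloxy)-2-lithiophenoxide F5. F5 is added to 11 at −78 °C and the mixture is quenched cold with pH 7 buffer. The fallback comes back to the route at 14.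

Step 11 (Tamao oxidation). Oxidation of the hindered diisopropylsilyl group may be slow. The pentacoordinate silicate formed under basic peroxide may instead expel O1 in a beta-elimination that opens ring C. The fallback is a two-stage Fleming-type oxidation and sets out from 16. The aryl O–Si bond is first cleaved with HF·pyridine in THF at 0 °C to give the isolated 3-(fluorodiisopropylsilyl) flavan with free 7-OH F6. F6 is then oxidised with m-chloroperbenzoic acid and KHF2 in DMF at room temperature, an electrophilic peracid oxidation at near-neutral pH in which no alkoxide or hydroperoxide anion is present. The migration of C3 from silicon to oxygen again goes with retention, and the fallback comes back to the route at 17.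

Further compounds
F1 | step 10 | (+)-dihydrorobinetin (bought), (2R,3R)-3,7-dihydroxy-2-(3,4,5-trihydroxyphenyl)chroman-4-one | Oc1ccc2c(c1)O[C@H](c1cc(O)c(O)c(O)c1)[C@@H](O)C2=O
F2 | step 10 | (+)-leucorobinetinidin, (2R,3S,4R)-2-(3,4,5-trihydroxyphenyl)chromane-3,4,7-triol | Oc1ccc2c(c1)O[C@H](c1cc(O)c(O)c(O)c1)[C@@H](O)[C@@H]2O
F3 | step 9 | 4-bromoresorcinol (bought) | Oc1ccc(Br)c(O)c1
F4 | step 9 | 5-(benzyloxy)-2-bromophenol | Oc1cc(OCc2ccccc2)ccc1Br
F5 | step 9 | lithium 5-(benzyloxy)-2-lithiophenoxide | [Li]Oc1cc(OCc2ccccc2)ccc1[Li]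
F6 | step 11 | 3-(fluorodiisopropylsilyl) nona-O-benzyl dimer with free 7-OH on ring D, upper unit (2R,3S,4R) | C(c1ccccc1)Oc1ccc2c(c1)O[C@H](c1cc(OCc5ccccc5)c(OCc5ccccc5)c(OCc5ccccc5)c1)[C@@H]([Si](F)(C(C)C)C(C)C)[C@H]2c2c(O)cc(OCc3ccccc3)c4c2O[C@H](c2cc(OCc3ccccc3)c(OCc3ccccc3)c(OCc3ccccc3)c2)[C@@H](OCc2ccccc2)C4
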